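The oxepane (C1, C2, C3, O, C16, C15, C14; eunicellane numbering) is not closed as an ether. It is carried as a six-membered carbocycle (C1, C2, C3, C16, C15, C14) in which C16 is a ketone bonded to quaternary C3. A Baeyer–Villiger oxidation then inserts the ring oxygen between C16 and C3 with retention, and the lactone is reduced to the ether. The key step exploits the ether oxygen flanked by the fully substituted C3 and the C16 methylene. The precursor, a trans-fused bicyclic 2,2,6-trisubstituted cyclohexanone, comes from an asymmetric Diels–Alder reaction, an allylboration and ring-closing metathesis; the tetrahydrofuran and oxonanone rings are closed afterwards.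

Key step: step 13

Remark on numbering: ring A = cyclohexane C1, C10, C11, C12, C13, C14; ring B = carbocycle C1, C2, C3, C16, C15, C14 (later the oxepane); tetrahydrofuran = C1, C2, O, C9, C10; oxonane = C2–C9 plus O; C17 = methyl on C15, C18 = methyl on C3, C20 = methyl on C12.

Assumption: the chiral catalysts of steps 6 and 7 are taken to induce in the sense of their accepted transition-state models (shielded Si face at C1; Re-face allyl transfer); if the opposite sense is found, the mirror-image catalyst is used.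

Step 1
Reactants: 1 methacrolein; 2 (triphenylphosphoranylidene)acetaldehyde
Product: 3 (2E)-4-methylpenta-2,4-dienal
Conditions: toluene, 80 °C
Reagents that add atoms: none
Why: Wittig olefination with the stabilised formylmethylene ylide adds two carbons and should give the E-enal, the conjugated product being less electrophilic than 1.

Step 2
Reactants: 3 (2E)-4-methylpenta-2,4-dienal
Product: 4 (2E)-4-methylpenta-2,4-dien-1-ol
Conditions: NaBH4, CeCl3·7H2O, MeOH, 0 °C
Reagents that add atoms: none
Why: Luche reduction delivers hydride 1,2 to the dienal and leaves the diene intact.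

Step 3
Reactants: 4 (2E)-4-methylpenta-2,4-dien-1-ol
Product: 5 tert-butyl{[(2E)-4-methylpenta-2,4-dien-1-yl]oxy}diphenylsilane
Conditions: t-BuPh2SiCl, imidazole, CH2Cl2, rt
Reagents that add atoms: tert-butyl(chloro)diphenylsilane CC(C)(C)[Si](Cl)(c1ccccc1)c1ccccc1
Why: Silylation of the primary allylic alcohol gives an ether that should survive acid, hydride and peracid until step 16.

Step 4
Reactants: 6 5-chloropent-1-yne
Product: 8 (1E)-5-chloro-1-iodo-2-methylpent-1-ene, via vinylalane 7 (not isolated)
Conditions: AlMe3, Cp2ZrCl2 (cat.), CH2Cl2, 0 °C to rt; then I2, THF, −30 °C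
Reagents that add atoms: trimethylaluminium C[Al](C)C; iodine II
Why: Negishi carboalumination adds methyl and aluminium syn across the alkyne (methyl to the internal carbon), and iodinolysis with retention should give the E-vinyl iodide; the methyl becomes C18.

Step 5
Reactants: 8 (1E)-5-chloro-1-iodo-2-methylpent-1-ene
Product: 11 2-[(2E)-6-chloro-3-methylhex-2-en-1-yl]-4,4,5,5-tetramethyl-1,3,2-dioxaborolane, via vinyllithium 9 (not isolated), via borate complex 10 (not isolated)
Conditions: t-BuLi (2 equiv), Et2O, −78 °C; then 2-(chloromethyl)-4,4,5,5-tetramethyl-1,3,2-dioxaborolane, −78 °C to rt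
Reagents that add atoms: 2-(chloromethyl)-4,4,5,5-tetramethyl-1,3,2-dioxaborolane ClCB1OC(C)(C)C(C)(C)O1
Why: Lithium–iodine exchange with retention, addition to boron and 1,2-metallate shift with loss of chloride (Matteson homologation) should give the allylboronate with the E-alkene intact.

Step 6
Reactants: 3 (2E)-4-methylpenta-2,4-dienal; 5 tert-butyl{[(2E)-4-methylpenta-2,4-dien-1-yl]oxy}diphenylsilane
Product: 12 (1S,2R,6R)-2-({[tert-butyl(diphenyl)silyl]oxy}methyl)-4-methyl-6-(prop-1-en-2-yl)cyclohex-3-ene-1-carbaldehyde (ring A; C1-CHO cis to the C10 side chain, trans to the C14 isopropenyl group)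
Conditions: (5R)-5-benzyl-2,2,3-trimethylimidazolidin-4-one hydrochloride (20 mol %), CH3CN/H2O 95:5, −10 °C to rt
Reagents that add atoms: none
Why: Iminium-catalysed Diels–Alder reaction: the diene terminus C13 bonds to the β-carbon C14, the E-dienophile gives the trans C1/C14 relation, the endo transition state gives the cis C1/C10 relation, and the catalyst benzyl group shields the Si face of C1, which sets the absolute configuration.

Step 7
Reactants: 12 ring A aldehyde; 11 2-[(2E)-6-chloro-3-methylhex-2-en-1-yl]-4,4,5,5-tetramethyl-1,3,2-dioxaborolane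
Product: 13 (1S,2R)-1-[(1S,2R,6R)-2-({[tert-butyl(diphenyl)silyl]oxy}methyl)-4-methyl-6-(prop-1-en-2-yl)cyclohex-3-en-1-yl]-2-(3-chloropropyl)-2-methylbut-3-en-1-ol (C2 carbinol; quaternary C3 with methyl, vinyl = C16 and 3-chloropropyl = C4, C5 plus one carbon)
Conditions: (R)-3,3′-bis(2,4,6-triisopropylphenyl)-1,1′-binaphthyl-2,2′-diyl hydrogen phosphate (5 mol %), 4 Å sieves, toluene, −30 °C
Reagents that add atoms: none
Why: Acid-catalysed allylboration through a closed Zimmerman–Traxler chair: the E-boronate places the chloropropyl chain anti and the methyl syn to the new hydroxyl (C3), and the chiral acid directs addition to the Re face of the aldehyde (C2).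

Step 8
Reactants: 13 homoallylic alcohol
Product: 14 tert-butyldimethylsilyl ether of 13 (C2-OTBS)
Conditions: t-BuMe2SiOTf, 2,6-lutidine, CH2Cl2, −78 to 0 °C
Reagents that add atoms: tert-butyldimethylsilyl triflate CC(C)(C)[Si](C)(C)OS(=O)(=O)C(F)(F)F
Why: The silyl triflate silylates the hindered alcohol, so that C2–O survives the oxidations and cannot attack the lactone or the oxocarbenium ion formed later.

Step 9
Reactants: 14 silyl ether
Product: 15 trans-fused ring A/ring B diene (C15=C16 with 15-methyl; C11=C12 with 12-methyl)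
Conditions: second-generation Grubbs catalyst RuCl2(=CHPh)(H2IMes)(PCy3) (5 mol %), toluene, 80 °C
Reagents that add atoms: none
Why: Ring-closing metathesis of the C3 vinyl and C14 isopropenyl groups closes six-membered ring B as a trisubstituted cyclohexene; the trans-diequatorial C1/C14 substituents hold the two olefins close.

Step 10
Reactants: 15 ring A/ring B diene
Product: 17 11,16-diol (C11-OH and C16-OH on the faces opposite the C10 side chain and the C3 chloropropyl group), via bis(alkylborane) 16 (not isolated)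
Conditions: BH3·THF, THF, 0 °C to rt; then NaOH, H2O2, 0 °C to rt
Reagents that add atoms: hydrogen peroxide OO
Why: Hydroboration–oxidation puts boron on the less substituted C11 and C16 and adds syn from the faces opposite the pseudoaxial C10 side chain (ring A) and the pseudoaxial chloropropyl group on C3 (ring B), which sets the C12 and C15 methyl stereocentres.

Step 11
Reactants: 17 11,16-diol
Product: 18 11,16-diketone
Conditions: Dess–Martin periodinane, NaHCO3, CH2Cl2, 0 °C to rt
Reagents that add atoms: none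
Why: Dess–Martin oxidation of both secondary alcohols under buffered conditions should not epimerise the α-methyl centres C12 and C15.

Step 12
Reactants: 18 11,16-diketone
Product: 19 11-hydroxy-16-ketone (C11-OH equatorial, cis to the 12-methyl group)
Conditions: LiAlH(OtBu)3, THF, −78 to −40 °C
Reagents that add atoms: none
Why: The bulky hydride reduces the 2,6-disubstituted C11 ketone and not the neopentylic C16 ketone, and attacks from the face opposite the axial substituents on C10 and C12, which gives the equatorial C11 alcohol of the target.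

Step 13
Reactants: 19 11-hydroxy-16-ketone
Product: 20 ε-lactone (C16(=O)–O–C3; oxepan-2-one ring C1, C2, C3, O, C16, C15, C14)
Conditions: mCPBA, NaHCO3, CH2Cl2, 0 °C to rt
Reagents that add atoms: 3-chloroperoxybenzoic acid OOC(=O)c1cccc(Cl)c1
Why: Baeyer–Villiger oxidation: the peracid adds to the C16 carbonyl (Criegee adduct) and the C3–C16 bond, anti-periplanar to the O–O bond, migrates to oxygen with loss of 3-chlorobenzoate. The closest known reaction type is the peracid oxidation of 2,2,6-trisubstituted cyclohexanones to ε-lactones. No ring is closed by cyclisation: the six-membered carbocycle (C1, C2, C3, C16, C15, C14) grows to the seven-membered lactone (C1, C2, C3, O, C16, C15, C14) by a 1,2-shift of C3 from carbon to oxygen. No new stereocentre forms: C3 migrates with retention, so the quaternary centre of step 7 becomes the tertiary ether centre, and the buffer should keep the axial C15 methyl from epimerising. The step needs regioselectivity (C3 over C15), secured by the higher migratory aptitude of the fully substituted carbon, and chemoselectivity, secured because no alkene remains after step 10 and the alcohol, chloride and silyl ethers are inert to peracid.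

Step 14
Reactants: 20 ε-lactone
Product: 21 lactol (C16 hemiacetal, anomers)
Conditions: i-Bu2AlH, CH2Cl2, −78 °C
Reagents that add atoms: none
Why: Half-reduction of the lactone; the tetrahedral aluminate is stable at −78 °C and no other reducible group is present.

Step 15
Reactants: 21 lactol
Product: 22 oxepane bis-silyl ether (C16 methylene)
Conditions: Et3SiH, BF3·OEt2, CH2Cl2, −78 to −20 °C
Reagents that add atoms: none
Why: Reductive deoxygenation: the lactol ionises to the oxocarbenium ion C16=O+–C3, which the silane reduces to the cyclic ether; the C2 silyl ether prevents bicyclic acetal formation.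

Step 16
Reactants: 22 oxepane bis-silyl ether
Product: 23 triol chloride (free 2-OH, 9-OH, 11-OH)
Conditions: Bu4NF, THF, rt to 50 °C
Reagents that add atoms: none
Why: Fluoride cleaves both silyl ethers; the primary chloride reacts much more slowly with fluoride.

Step 17
Reactants: 23 triol chloride
Product: 26 allyl triol (C3-allyl = C4 C5 plus terminal CH2), via selenide 24 (not isolated), via selenoxide 25 (not isolated)
Conditions: (PhSe)2, NaBH4, EtOH, 50 °C; then H2O2, THF, 0 °C to rt
Reagents that add atoms: none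
Why: Selenolate displaces the primary chloride, and oxidation to the selenoxide with syn-elimination should give the terminal alkene, so the allyl group appears only after the hydroboration, peracid and oxocarbenium steps.

Step 18
Reactants: 26 allyl triol
Product: 28 lactol (tetrahydrofuran ring C1 C2 O C9 C10 closed; 9-OH anomers), via hydroxy aldehyde 27 (not isolated)
Conditions: TEMPO (cat.), PhI(OAc)2 (1.1 equiv), CH2Cl2, rt
Reagents that add atoms: none
Why: The oxoammonium oxidation takes only the primary C9 alcohol; the aldehyde is trapped by the cis C2 hydroxyl as the five-membered lactol, and the hindered C11 alcohol is left.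

Step 19
Reactants: 28 lactol
Product: 29 9,11-diacetate
Conditions: Ac2O, pyridine, DMAP (cat.), CH2Cl2, rt
Reagents that add atoms: acetic anhydride CC(=O)OC(C)=O
Why: One acetylation installs the C11 acetate of the target and the anomeric leaving group at C9.

Step 20
Reactants: 29 9,11-diacetate; 30 2-(trimethylsilyloxy)buta-1,3-diene
Product: 31 vinyl ketone (C9–C8H2–C7(=O)–CH=CH2)
Conditions: BF3·OEt2, CH2Cl2, −78 °C
Reagents that add atoms: none
Why: Mukaiyama-type addition of the silyl enol ether to the C9 oxocarbenium ion; attack on the convex face, anti to the C10–C11 bond of cis-fused ring A, should place C8 cis to C3 across the tetrahydrofuran and set C9.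

Step 21
Reactants: 31 vinyl ketone
Product: 32 nine-membered Z-enone (C5=C6–C7=O)
Conditions: second-generation Grubbs catalyst RuCl2(=CHPh)(H2IMes)(PCy3) (10 mol %), CH2Cl2 (2 mM), 40 °C
Reagents that add atoms: none
Why: Ring-closing metathesis of the C3 allyl group with the vinyl ketone closes the oxonane ring (C2–C9 plus O); the cis-2,5 arrangement on the tetrahydrofuran brings the chains together.

Step 22
Reactants: 32 nine-membered enone
Product: 33 target CNP0288436.2
Conditions: H2 (1 atm), Pd/C, EtOAc, rt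
Reagents that add atoms: none
Why: Catalytic hydrogenation of the only remaining C=C bond; ketone, acetate and ethers are inert.

Compound list
1 | methacrolein | CC(=C)C=O | starting material
2 | (triphenylphosphoranylidene)acetaldehyde | O=CC=P(c1ccccc1)(c1ccccc1)c1ccccc1 | starting material
3 | (2E)-4-methylpenta-2,4-dienal | CC(=C)/C=C/C=O | intermediate
4 | (2E)-4-methylpenta-2,4-dien-1-ol | CC(=C)/C=C/CO | intermediate
5 | tert-butyl{[(2E)-4-methylpenta-2,4-dien-1-yl]oxy}diphenylsilane | CC(=C)/C=C/CO[Si](c1ccccc1)(c1ccccc1)C(C)(C)C | intermediate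
6 | 5-chloropent-1-yne | C#CCCCCl | starting material
7 | [(1E)-5-chloro-2-methylpent-1-en-1-yl]dimethylalane | C[Al](C)/C=C(\C)CCCCl | intermediate
8 | (1E)-5-chloro-1-iodo-2-methylpent-1-ene | I/C=C(\C)CCCCl | intermediate
9 | [(1E)-5-chloro-2-methylpent-1-en-1-yl]lithium | [Li]/C=C(\C)CCCCl | intermediate
10 | lithium (chloromethyl)[(1E)-5-chloro-2-methylpent-1-en-1-yl](pinacolato)borate | [Li+].ClC[B-]1(/C=C(\C)CCCCl)OC(C)(C)C(C)(C)O1 | intermediate
11 | 2-[(2E)-6-chloro-3-methylhex-2-en-1-yl]-4,4,5,5-tetramethyl-1,3,2-dioxaborolane | CC1(C)OB(C/C=C(\C)CCCCl)OC1(C)C | intermediate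
12 | (1S,2R,6R)-2-({[tert-butyl(diphenyl)silyl]oxy}methyl)-4-methyl-6-(prop-1-en-2-yl)cyclohex-3-ene-1-carbaldehyde | O=C[C@@H]1[C@H](CO[Si](c2ccccc2)(c2ccccc2)C(C)(C)C)C=C(C)C[C@H]1C(C)=C | intermediate
13 | (1S,2R)-1-[ring A of 12]-2-(3-chloropropyl)-2-methylbut-3-en-1-ol (C2-OH syn to C18, anti to the chloropropyl chain) | O[C@@H]([C@@H]1[C@H](CO[Si](c2ccccc2)(c2ccccc2)C(C)(C)C)C=C(C)C[C@H]1C(C)=C)[C@@](C)(C=C)CCCCl | intermediate
14 | C2 tert-butyldimethylsilyl ether of 13 | CC(C)(C)[Si](C)(C)O[C@@H]([C@@H]1[C@H](CO[Si](c2ccccc2)(c2ccccc2)C(C)(C)C)C=C(C)C[C@H]1C(C)=C)[C@@](C)(C=C)CCCCl | intermediate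
15 | trans-fused ring A/ring B diene: C15=C16 (15-methyl), C11=C12 (12-methyl), 2-OTBS, 3-methyl-3-(3-chloropropyl), 10-CH2OTBDPS cis to C2 | CC(C)(C)[Si](C)(C)O[C@H]1[C@@H]2[C@H](CO[Si](c3ccccc3)(c3ccccc3)C(C)(C)C)C=C(C)C[C@H]2C(C)=C[C@@]1(C)CCCCl | intermediate
16 | 11,16-bis(borane) adduct of 15 | CC(C)(C)[Si](C)(C)O[C@H]1[C@@H]2[C@H](CO[Si](c3ccccc3)(c3ccccc3)C(C)(C)C)[C@@H](B)[C@H](C)C[C@H]2[C@@H](C)[C@H](B)[C@@]1(C)CCCCl | intermediate
17 | 11,16-diol (11-OH trans to 12-methyl; 15-methyl cis to the C3 chain) | CC(C)(C)[Si](C)(C)O[C@H]1[C@@H]2[C@H](CO[Si](c3ccccc3)(c3ccccc3)C(C)(C)C)[C@@H](O)[C@H](C)C[C@H]2[C@@H](C)[C@H](O)[C@@]1(C)CCCCl | intermediate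
18 | 11,16-diketone | CC(C)(C)[Si](C)(C)O[C@H]1[C@@H]2[C@H](CO[Si](c3ccccc3)(c3ccccc3)C(C)(C)C)C(=O)[C@H](C)C[C@H]2[C@@H](C)C(=O)[C@@]1(C)CCCCl | intermediate
19 | 11-hydroxy-16-ketone (11-OH cis to 12-methyl) | CC(C)(C)[Si](C)(C)O[C@H]1[C@@H]2[C@H](CO[Si](c3ccccc3)(c3ccccc3)C(C)(C)C)[C@H](O)[C@H](C)C[C@H]2[C@@H](C)C(=O)[C@@]1(C)CCCCl | intermediate
20 | ε-lactone (C16 carbonyl, ring oxygen on C3) | CC(C)(C)[Si](C)(C)O[C@H]1[C@@H]2[C@H](CO[Si](c3ccccc3)(c3ccccc3)C(C)(C)C)[C@H](O)[C@H](C)C[C@H]2[C@@H](C)C(=O)O[C@@]1(C)CCCCl | intermediate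
21 | lactol (C16 hemiacetal, anomers) | CC(C)(C)[Si](C)(C)O[C@H]1[C@@H]2[C@H](CO[Si](c3ccccc3)(c3ccccc3)C(C)(C)C)[C@H](O)[C@H](C)C[C@H]2[C@@H](C)C(O)O[C@@]1(C)CCCCl | intermediate
22 | oxepane bis-silyl ether | CC(C)(C)[Si](C)(C)O[C@H]1[C@@H]2[C@H](CO[Si](c3ccccc3)(c3ccccc3)C(C)(C)C)[C@H](O)[C@H](C)C[C@H]2[C@@H](C)CO[C@@]1(C)CCCCl | intermediate
23 | oxepane triol with 3-chloropropyl on C3 | O[C@H]1[C@@H]2[C@H](CO)[C@H](O)[C@H](C)C[C@H]2[C@@H](C)CO[C@@]1(C)CCCCl | intermediate
24 | phenyl selenide of 23 | O[C@H]1[C@@H]2[C@H](CO)[C@H](O)[C@H](C)C[C@H]2[C@@H](C)CO[C@@]1(C)CCC[Se]c1ccccc1 | intermediate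
25 | selenoxide of 24 | O[C@H]1[C@@H]2[C@H](CO)[C@H](O)[C@H](C)C[C@H]2[C@@H](C)CO[C@@]1(C)CCC[Se](=O)c1ccccc1 | intermediate
26 | oxepane triol with allyl on C3 | O[C@H]1[C@@H]2[C@H](CO)[C@H](O)[C@H](C)C[C@H]2[C@@H](C)CO[C@@]1(C)CC=C | intermediate
27 | C9 aldehyde (2,11-diol) | O[C@H]1[C@@H]2[C@H](C=O)[C@H](O)[C@H](C)C[C@H]2[C@@H](C)CO[C@@]1(C)CC=C | intermediate
28 | tricyclic lactol (ring A, oxepane, tetrahydrofuran; 9-OH anomers; 11-OH) | O[C@H]1[C@@H]2[C@@H]3[C@@H](C[C@H]1C)[C@@H](C)CO[C@@](C)(CC=C)[C@H]3OC2O | intermediate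
29 | 9,11-diacetate of 28 | CC(=O)O[C@H]1[C@@H]2[C@@H]3[C@@H](C[C@H]1C)[C@@H](C)CO[C@@](C)(CC=C)[C@H]3OC2OC(C)=O | intermediate
30 | 2-(trimethylsilyloxy)buta-1,3-diene | C=CC(=C)O[Si](C)(C)C | starting material
31 | vinyl ketone (9S; C8 cis to C3 on the tetrahydrofuran) | CC(=O)O[C@H]1[C@@H]2[C@@H]3[C@@H](C[C@H]1C)[C@@H](C)CO[C@@](C)(CC=C)[C@H]3O[C@H]2CC(=O)C=C | intermediate
32 | tetracyclic Z-enone (C5=C6) | CC(=O)O[C@H]1[C@@H]2[C@@H]3[C@@H](C[C@H]1C)[C@@H](C)CO[C@@]1(C)C/C=C\C(=O)C[C@@H]2O[C@@H]31 | intermediate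
33 | target CNP0288436.2 (1S,2S,3S,9S,10R,11R,12R,14S,15R in the numbering used here) | CC(=O)O[C@H]1[C@@H]2[C@@H]3[C@@H](C[C@H]1C)[C@@H](C)CO[C@@]1(C)CCCC(=O)C[C@@H]2O[C@@H]31 | target

Total step count: 22. Longest linear sequence: 20 steps (steps 1–3 and 6–22).

Steps most likely to fail

Step 6. The cycloaddition may be slow with a β-substituted dienal, may occur in part at the γ,δ-alkene, or may lose endo and facial selectivity. Fallback (auxiliary control in place of catalyst control): it sets out from 3 and 5 and returns at 12. Pinnick oxidation of 3 (NaClO2, NaH2PO4, 2-methylbut-2-ene) should give (2E)-4-methylpenta-2,4-dienoic acid F1. Activation as the mixed pivalic anhydride and acylation of lithiated (4R)-4-benzyl-1,3-oxazolidin-2-one should give the N-dienoyl oxazolidinone F2. Its Et2AlCl-promoted Diels–Alder reaction with 5 (CH2Cl2, −30 °C) through the chelated s-cis imide should give the imide adduct F3. LiBH4 in THF/MeOH should cleave the auxiliary to the primary alcohol F4, and Dess–Martin oxidation gives 12.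

Step 7. Allyl transfer from the γ,γ-disubstituted boronate may be slow, and the catalyst may fail to override the facial preference of the α-branched aldehyde (mismatched double diastereodifferentiation). Fallback (stoichiometric reagent control): it sets out from 8 and 12 and returns at 13. Lithium–iodine exchange of 8, trapping with diisopropyl (chloromethyl)boronate and ester exchange with diisopropyl (2S,3S)-tartrate should give the tartrate-modified allylboronate F5. Its uncatalysed addition to 12 (toluene, 4 Å sieves, −78 °C) goes through the same closed chair and should give 13.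

Step 21. The electron-poor vinyl ketone may initiate poorly, and oligomerisation or cross-metathesis may outrun closure of the strained nine-membered enone. Fallback (ring closure at the allylic silyl ether oxidation level): it sets out from 31 and returns at 32. Luche reduction of 31 should give the allylic alcohol F6 (C7 epimers). Et3SiCl/imidazole should give the triethylsilyl ether F7. Ring-closing metathesis with the second-generation Grubbs catalyst should give the cyclic allylic silyl ether F8. HF·pyridine should give the cyclic allylic alcohol F9, and MnO2 oxidation gives 32.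

Further compounds
F1 | step 6 | (2E)-4-methylpenta-2,4-dienoic acid | CC(=C)/C=C/C(O)=O
F2 | step 6 | (4R)-4-benzyl-3-[(2E)-4-methylpenta-2,4-dienoyl]-1,3-oxazolidin-2-one | C=C(C)/C=C/C(=O)N1[C@H](Cc2ccccc2)COC1=O
F3 | step 6 | N-acyl oxazolidinone Diels–Alder adduct (ring A as in 12, imide in place of CHO) | O=C([C@@H]1[C@H](CO[Si](c2ccccc2)(c2ccccc2)C(C)(C)C)C=C(C)C[C@H]1C(C)=C)N1[C@H](Cc2ccccc2)COC1=O
F4 | step 6 | ring A primary alcohol (CH2OH in place of CHO of 12) | OC[C@@H]1[C@H](CO[Si](c2ccccc2)(c2ccccc2)C(C)(C)C)C=C(C)C[C@H]1C(C)=C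
F5 | step 7 | diisopropyl (4S,5S)-2-[(2E)-6-chloro-3-methylhex-2-en-1-yl]-1,3,2-dioxaborolane-4,5-dicarboxylate | CC(C)OC(=O)[C@H]1OB(C/C=C(\C)CCCCl)O[C@@H]1C(=O)OC(C)C
F6 | step 21 | allylic alcohol from 31 (C7-OH, epimers) | CC(=O)O[C@H]1[C@@H]2[C@@H]3[C@@H](C[C@H]1C)[C@@H](C)CO[C@@](C)(CC=C)[C@H]3O[C@H]2CC(O)C=C
F7 | step 21 | triethylsilyl ether of F6 | CC(=O)O[C@H]1[C@@H]2[C@@H]3[C@@H](C[C@H]1C)[C@@H](C)CO[C@@](C)(CC=C)[C@H]3O[C@H]2CC(O[Si](CC)(CC)CC)C=C
F8 | step 21 | nine-membered cyclic allylic triethylsilyl ether (C5=C6, C7-OSiEt3) | CC(=O)O[C@H]1[C@@H]2[C@@H]3[C@@H](C[C@H]1C)[C@@H](C)CO[C@@]1(C)C/C=C\C(O[Si](CC)(CC)CC)C[C@@H]2O[C@@H]31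
F9 | step 21 | nine-membered cyclic allylic alcohol (C5=C6, C7-OH) | CC(=O)O[C@H]1[C@@H]2[C@@H]3[C@@H](C[C@H]1C)[C@@H](C)CO[C@@]1(C)C/C=C\C(O)C[C@@H]2O[C@@H]31
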